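The bond between ring carbon C1' (the CH stereocentre of the 2,6,6-trimethyl-4-oxocyclohex-2-enyl ring) and chain carbon C13 is made by a decarboxylative Ireland–Claisen rearrangement that exploits the ring's allylic triad C1'–C2'(Me)=C3'. In the precursor the polyenoate chain, extended by one carboxyl carbon and carrying a tosyl group at C13, is tethered as an ester to O–C3' of an (S)-cyclohexenol with its double bond at C1'=C2' and C4' masked as a dioxolane. One operation forms C1'–C13 with 1,3-chirality transfer next to the gem-dimethyl carbon, moves the alkene to C2'=C3' and expels the tether as CO2; sulfinate elimination and ketal hydrolysis complete polyene and enone.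

Key step: step 10

Numbering: ring atoms are primed as in the 2,6,6-trimethyl-4-oxocyclohex-2-en-1-yl group of the target (C1' = CH stereocentre, C4' = C=O); the chain is numbered from the ester carbon (C13 = CH bonded to C1').
Remark on the chemistry: in the CBS reduction (step 3) the spiroketal carbon is assumed to act as the larger carbonyl substituent; the catalyst enantiomer that gives the configuration drawn is used.

Step 1
Reactants: 1 2-hydroxy-3,5,5-trimethylcyclohex-2-en-1-one (2-hydroxyisophorone)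
Product: 2 7,9,9-trimethyl-1,4-dioxaspiro[4.5]decan-6-one (racemic)
Conditions: ethylene glycol, p-TsOH (cat.), benzene, reflux, Dean–Stark
Reagents that add atoms: ethylene glycol, OCCO
Why: Acid-catalysed ketalisation with azeotropic removal of water: the diol should add to the less hindered C1 carbonyl (next to CH2) of the diosphenol and the remaining enol then ketonises, which fixes the pattern ketal carbon / ketone / CH(Me); the CH(Me) centre forms racemic and is removed in step 2.

Step 2
Reactants: 2 7,9,9-trimethyl-1,4-dioxaspiro[4.5]decan-6-one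
Product: 3 7,9,9-trimethyl-1,4-dioxaspiro[4.5]dec-7-en-6-one
Conditions: IBX (1.5 equiv), DMSO/toluene, 70 °C
Reagents that add atoms: none
Why: IBX dehydrogenation of a ketone via its enol: 2 can enolise only towards C7 (C5 is the spiro carbon), so the conjugated endocyclic 2-methyl enone is the only α,β-unsaturated product possible.

Step 3
Reactants: 3 7,9,9-trimethyl-1,4-dioxaspiro[4.5]dec-7-en-6-one
Product: 4 (6S)-7,9,9-trimethyl-1,4-dioxaspiro[4.5]dec-7-en-6-ol
Conditions: 2-methyl-CBS-oxazaborolidine (0.2 equiv, its enantiomer chosen for the 6S alcohol), catecholborane, toluene, −78 to −40 °C; aq. NaOH work-up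
Reagents that add atoms: none
Why: Corey–Bakshi–Shibata reduction: the oxazaborolidine–borane complex delivers hydride 1,2 to one face of the enone carbonyl, and with the spiroketal carbon as the larger flank the appropriate catalyst enantiomer should give the (6S)-carbinol; catecholborane at low temperature spares the trisubstituted alkene and the ketal.

Step 4
Reactants: 4 (6S)-7,9,9-trimethyl-1,4-dioxaspiro[4.5]dec-7-en-6-ol; 5 [(4-methylphenyl)sulfonyl]acetic acid
Product: 6 (6S)-7,9,9-trimethyl-1,4-dioxaspiro[4.5]dec-7-en-6-yl [(4-methylphenyl)sulfonyl]acetate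
Conditions: DCC, DMAP (cat.), CH2Cl2, 0 °C to rt
Reagents that add atoms: none
Why: Steglich esterification acylates the hindered secondary allylic alcohol under neutral conditions with retention, since the C–O bond of the carbinol is not broken.

Step 5
Reactants: 7 (2E)-4,4-dimethoxybut-2-enal; 8 methyl 2-(triphenylphosphoranylidene)propanoate
Product: 10 methyl (2E,4E)-2-methyl-6-oxohexa-2,4-dienoate, via acetal dienoate 9 (not isolated)
Conditions: CH2Cl2, rt; then 1 M HCl, THF, rt
Reagents that add atoms: water, O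
Why: Wittig olefination with a stabilised ylide is E-selective for the new trisubstituted double bond and chemoselective for the aldehyde, and dilute acid then hydrolyses the dimethyl acetal without touching the ester.

Step 6
Reactants: 10 methyl (2E,4E)-2-methyl-6-oxohexa-2,4-dienoate; 11 2-(triphenylphosphoranylidene)propanal
Product: 12 methyl (2E,4E,6E)-2,7-dimethyl-8-oxoocta-2,4,6-trienoate
Conditions: toluene, 80 °C
Reagents that add atoms: none
Why: Wittig olefination with the stabilised formyl ylide gives the E-α-methyl enal and stops after one homologation because that product is far less electrophilic than the unbranched aldehyde 10.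

Step 7
Reactants: 12 methyl (2E,4E,6E)-2,7-dimethyl-8-oxoocta-2,4,6-trienoate; 13 (1,3-dioxolan-2-ylmethyl)triphenylphosphonium bromide
Product: 15 methyl (2E,4E,6E,8E)-2,7-dimethyl-10-oxodeca-2,4,6,8-tetraenoate, via vinyl dioxolane 14 (not isolated)
Conditions: LiOMe, DMF, 80 °C; then 1 M HCl, THF, rt; I2 (cat.), CH2Cl2, rt
Reagents that add atoms: water, O
Why: Wittig two-carbon homologation with the dioxolanylmethyl ylide (methoxide as base matches the methyl ester), followed by acid hydrolysis of the vinyl dioxolane; acid and a trace of iodine equilibrate the new disubstituted double bond to E.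

Step 8
Reactants: 15 methyl (2E,4E,6E,8E)-2,7-dimethyl-10-oxodeca-2,4,6,8-tetraenoate; 11 2-(triphenylphosphoranylidene)propanal
Product: 16 methyl (2E,4E,6E,8E,10E)-2,7,11-trimethyl-12-oxododeca-2,4,6,8,10-pentaenoate
Conditions: toluene, 80 °C
Reagents that add atoms: none
Why: A second Wittig olefination with the stabilised formyl ylide adds the E-C(Me)=CH–CHO terminus; the unbranched dienal 15 reacts, the α-methyl enal product does not.

Step 9
Reactants: 6 (6S)-7,9,9-trimethyl-1,4-dioxaspiro[4.5]dec-7-en-6-yl [(4-methylphenyl)sulfonyl]acetate; 16 methyl (2E,4E,6E,8E,10E)-2,7,11-trimethyl-12-oxododeca-2,4,6,8,10-pentaenoate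
Product: 18 14-[(6S)-7,9,9-trimethyl-1,4-dioxaspiro[4.5]dec-7-en-6-yl] 1-methyl (2E,4E,6E,8E,10E)-2,7,11-trimethyl-13-[(4-methylphenyl)sulfonyl]tetradeca-2,4,6,8,10-pentaenedioate (both C13 epimers), via Knoevenagel adduct 17 (not isolated)
Conditions: piperidine (cat.), AcOH (cat.), 4 Å MS, toluene, 60 °C; then NaBH4, THF/MeOH, −20 to 0 °C; AcOH quench
Reagents that add atoms: none
Why: Knoevenagel condensation of the acidic sulfonylacetate CH2 with the polyenal, then conjugate (1,4) reduction of the doubly activated alkylidene by NaBH4 (a reductive alkylation that avoids a labile polyenyl halide) to the sodium enolate of 18, which is inert to further reduction; the sulfonyl-bearing carbon forms as both epimers, and the carbinol centre of 6 is not involved.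

Step 10
Reactants: 18 14-[(6S)-7,9,9-trimethyl-1,4-dioxaspiro[4.5]dec-7-en-6-yl] 1-methyl (2E,4E,6E,8E,10E)-2,7,11-trimethyl-13-[(4-methylphenyl)sulfonyl]tetradeca-2,4,6,8,10-pentaenedioate
Product: 21 methyl (2E,4E,6E,8E,10E)-2,7,11-trimethyl-13-[(4-methylphenyl)sulfonyl]-13-[(8S)-7,9,9-trimethyl-1,4-dioxaspiro[4.5]dec-6-en-8-yl]trideca-2,4,6,8,10-pentaenoate (both C13 epimers), via silyl ketene acetal 19 (not isolated), via trimethylsilyl ester 20 (not isolated)
Conditions: BSA (0.2 equiv), KOAc (0.1 equiv), toluene, 110 °C, Ar, dark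
Reagents that add atoms: none
Why: Decarboxylative Ireland–Claisen rearrangement: catalytic BSA/KOAc silylates the α-sulfonyl ester to ketene acetal 19, which undergoes a concerted [3,3] shift across the ring allyl unit, breaking the C3'–O bond and making C1'–C13 on the same ring face, to give silyl ester 20; acetate removes the silyl group and the α-sulfonyl carboxylate loses CO2 to give sulfone 21 and return the silyl and acetate carriers. The closest known reactions are the decarboxylative Claisen rearrangement of allylic tosylacetates (α-substituted cases included) and Claisen rearrangements of 2,4,4-trimethylcyclohex-2-en-1-ol derivatives, which place a carbon substituent on the same neopentyl ring carbon. No ring is closed. The new stereocentre C1' is controlled by suprafacial 1,3-chirality transfer from the (S)-carbinol carbon C3' through the cyclic six-membered transition state, so the (6S)-ester should give the (8S)-product whatever the ketene-acetal geometry; the sulfonyl-bearing centre C13 forms as a mixture and is erased in step 11. The step needs enolisation at C13 and not at the vinylogous C–H positions of the pentaenoate, which the far more acidic α-sulfonyl ester C–H secures, and rearrangement instead of ionisation of the allylic ester, which the non-polar medium and the absence of Lewis acid favour. The tether carbon leaves as CO2, so nothing of the ester linkage remains in the product.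

Step 11
Reactants: 21 methyl (2E,4E,6E,8E,10E)-2,7,11-trimethyl-13-[(4-methylphenyl)sulfonyl]-13-[(8S)-7,9,9-trimethyl-1,4-dioxaspiro[4.5]dec-6-en-8-yl]trideca-2,4,6,8,10-pentaenoate
Product: 22 methyl (2E,4E,6E,8E,10E,12E)-2,7,11-trimethyl-13-[(8S)-7,9,9-trimethyl-1,4-dioxaspiro[4.5]dec-6-en-8-yl]trideca-2,4,6,8,10,12-hexaenoate
Conditions: NaOMe (2 equiv), THF/MeOH, 0 °C to rt, Ar, dark
Reagents that add atoms: none
Why: E1cB elimination of p-toluenesulfinate, the sulfone method of polyene synthesis: methoxide removes a C12–H, which is vinylogous to the ester through the pentaene, and loss of sulfinate from C13 gives the conjugated hexaene with the thermodynamically preferred E-12,13 bond; with the enone still masked the C1'–H is only allylic and the stereocentre is safe.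

Step 12
Reactants: 22 methyl (2E,4E,6E,8E,10E,12E)-2,7,11-trimethyl-13-[(8S)-7,9,9-trimethyl-1,4-dioxaspiro[4.5]dec-6-en-8-yl]trideca-2,4,6,8,10,12-hexaenoate
Product: 23 methyl (2E,4E,6E,8E,10E,12E)-2,7,11-trimethyl-13-[(1S)-2,6,6-trimethyl-4-oxocyclohex-2-en-1-yl]trideca-2,4,6,8,10,12-hexaenoate (CNP0164953.1)
Conditions: PPTS (cat.), acetone/H2O, rt, dark
Reagents that add atoms: water, O
Why: Mild acid-catalysed hydrolysis of the allylic dioxolane releases the C4' ketone, already conjugated with C2'=C3'; the buffered acid avoids dienol formation at C1' and acid isomerisation of the polyene.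

Compound list
1 | 2-hydroxy-3,5,5-trimethylcyclohex-2-en-1-one | CC1=C(O)C(=O)CC(C)(C)C1 | starting material
2 | 7,9,9-trimethyl-1,4-dioxaspiro[4.5]decan-6-one (racemic) | CC1CC(C)(C)CC2(OCCO2)C1=O | intermediate
3 | 7,9,9-trimethyl-1,4-dioxaspiro[4.5]dec-7-en-6-one | CC1=CC(C)(C)CC2(OCCO2)C1=O | intermediate
4 | (6S)-7,9,9-trimethyl-1,4-dioxaspiro[4.5]dec-7-en-6-ol | O[C@H]1C(C)=CC(C)(C)CC12OCCO2 | intermediate
5 | [(4-methylphenyl)sulfonyl]acetic acid | Cc1ccc(cc1)S(=O)(=O)CC(=O)O | starting material
6 | (6S)-7,9,9-trimethyl-1,4-dioxaspiro[4.5]dec-7-en-6-yl [(4-methylphenyl)sulfonyl]acetate | Cc1ccc(cc1)S(=O)(=O)CC(=O)O[C@H]1C(C)=CC(C)(C)CC12OCCO2 | intermediate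
7 | (2E)-4,4-dimethoxybut-2-enal | COC(OC)/C=C/C=O | starting material
8 | methyl 2-(triphenylphosphoranylidene)propanoate | COC(=O)C(C)=P(c1ccccc1)(c1ccccc1)c1ccccc1 | starting material
9 | methyl (2E,4E)-6,6-dimethoxy-2-methylhexa-2,4-dienoate | COC(=O)/C(C)=C/C=C/C(OC)OC | intermediate
10 | methyl (2E,4E)-2-methyl-6-oxohexa-2,4-dienoate | COC(=O)/C(C)=C/C=C/C=O | intermediate
11 | 2-(triphenylphosphoranylidene)propanal | CC(C=O)=P(c1ccccc1)(c1ccccc1)c1ccccc1 | starting material
12 | methyl (2E,4E,6E)-2,7-dimethyl-8-oxoocta-2,4,6-trienoate | COC(=O)/C(C)=C/C=C/C=C(C)/C=O | intermediate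
13 | (1,3-dioxolan-2-ylmethyl)triphenylphosphonium bromide | [Br-].C1COC(C[P+](c2ccccc2)(c2ccccc2)c2ccccc2)O1 | starting material
14 | methyl (2E,4E,6E)-9-(1,3-dioxolan-2-yl)-2,7-dimethylnona-2,4,6,8-tetraenoate (8E/8Z mixture) | COC(=O)/C(C)=C/C=C/C=C(C)/C=CC1OCCO1 | intermediate
15 | methyl (2E,4E,6E,8E)-2,7-dimethyl-10-oxodeca-2,4,6,8-tetraenoate | COC(=O)/C(C)=C/C=C/C=C(C)/C=C/C=O | intermediate
16 | methyl (2E,4E,6E,8E,10E)-2,7,11-trimethyl-12-oxododeca-2,4,6,8,10-pentaenoate | COC(=O)/C(C)=C/C=C/C=C(C)/C=C/C=C(C)/C=O | intermediate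
17 | 14-[(6S)-7,9,9-trimethyl-1,4-dioxaspiro[4.5]dec-7-en-6-yl] 1-methyl (2E,4E,6E,8E,10E)-2,7,11-trimethyl-13-[(4-methylphenyl)sulfonyl]tetradeca-2,4,6,8,10,12-hexaenedioate (12,13-geometry not defined) | COC(=O)/C(C)=C/C=C/C=C(C)/C=C/C=C(C)/C=C(C(=O)O[C@H]1C(C)=CC(C)(C)CC12OCCO2)S(=O)(=O)c1ccc(C)cc1 | intermediate
18 | 14-[(6S)-7,9,9-trimethyl-1,4-dioxaspiro[4.5]dec-7-en-6-yl] 1-methyl (2E,4E,6E,8E,10E)-2,7,11-trimethyl-13-[(4-methylphenyl)sulfonyl]tetradeca-2,4,6,8,10-pentaenedioate (both C13 epimers) | COC(=O)/C(C)=C/C=C/C=C(C)/C=C/C=C(C)/CC(C(=O)O[C@H]1C(C)=CC(C)(C)CC12OCCO2)S(=O)(=O)c1ccc(C)cc1 | intermediate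
19 | methyl (2E,4E,6E,8E,10E)-2,7,11-trimethyl-13-[(4-methylphenyl)sulfonyl]-14-{[(6S)-7,9,9-trimethyl-1,4-dioxaspiro[4.5]dec-7-en-6-yl]oxy}-14-[(trimethylsilyl)oxy]tetradeca-2,4,6,8,10,13-hexaenoate | COC(=O)/C(C)=C/C=C/C=C(C)/C=C/C=C(C)/CC(=C(O[Si](C)(C)C)O[C@H]1C(C)=CC(C)(C)CC12OCCO2)S(=O)(=O)c1ccc(C)cc1 | intermediate
20 | methyl (2E,4E,6E,8E,10E)-2,7,11-trimethyl-13-[(4-methylphenyl)sulfonyl]-14-oxo-13-[(8S)-7,9,9-trimethyl-1,4-dioxaspiro[4.5]dec-6-en-8-yl]-14-[(trimethylsilyl)oxy]tetradeca-2,4,6,8,10-pentaenoate | COC(=O)/C(C)=C/C=C/C=C(C)/C=C/C=C(C)/CC(C(=O)O[Si](C)(C)C)(S(=O)(=O)c1ccc(C)cc1)[C@@H]1C(C)=CC2(OCCO2)CC1(C)C | intermediate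
21 | methyl (2E,4E,6E,8E,10E)-2,7,11-trimethyl-13-[(4-methylphenyl)sulfonyl]-13-[(8S)-7,9,9-trimethyl-1,4-dioxaspiro[4.5]dec-6-en-8-yl]trideca-2,4,6,8,10-pentaenoate (both C13 epimers) | COC(=O)/C(C)=C/C=C/C=C(C)/C=C/C=C(C)/CC([C@@H]1C(C)=CC2(OCCO2)CC1(C)C)S(=O)(=O)c1ccc(C)cc1 | intermediate
22 | methyl (2E,4E,6E,8E,10E,12E)-2,7,11-trimethyl-13-[(8S)-7,9,9-trimethyl-1,4-dioxaspiro[4.5]dec-6-en-8-yl]trideca-2,4,6,8,10,12-hexaenoate | COC(=O)/C(C)=C/C=C/C=C(C)/C=C/C=C(C)/C=C/[C@@H]1C(C)=CC2(OCCO2)CC1(C)C | intermediate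
23 | methyl (2E,4E,6E,8E,10E,12E)-2,7,11-trimethyl-13-[(1S)-2,6,6-trimethyl-4-oxocyclohex-2-en-1-yl]trideca-2,4,6,8,10,12-hexaenoate | COC(=O)/C(C)=C/C=C/C=C(C)/C=C/C=C(C)/C=C/[C@@H]1C(C)=CC(=O)CC1(C)C | target

Total step count: 12. Longest linear sequence: 8 steps (steps 1–4 and 9–12 from 1; the chain branch, steps 5–8 and 9–12 from 7, is equally long).

Steps most likely to fail

Step 10 (key step). The [3,3] shift of the fully substituted ketene acetal onto the neopentyl ring carbon C1' may be too slow, so that thermal E/Z isomerisation or electrocyclisation of the pentaenoate, or ionisation of the allylic ester, competes. The fallback sets out from 6 and 16 and returns at 21; it makes the C1'–C13 bond first with the small fragment and attaches the chain afterwards by sulfone alkylation. Ester 6 itself undergoes the parent decarboxylative Claisen rearrangement (BSA, KOAc cat., toluene, 110 °C) to (8S)-7,9,9-trimethyl-8-{[(4-methylphenyl)sulfonyl]methyl}-1,4-dioxaspiro[4.5]dec-6-ene F1. Its lithio derivative (n-BuLi, THF, −78 °C) is alkylated with methyl (2E,4E,6E,8E,10E)-12-bromo-2,7,11-trimethyldodeca-2,4,6,8,10-pentaenoate F3, which is made from 16 via methyl (2E,4E,6E,8E,10E)-12-hydroxy-2,7,11-trimethyldodeca-2,4,6,8,10-pentaenoate F2 as in the fallback for step 9. This gives 21.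

Step 3. Both flanks of the carbonyl are fully substituted carbons, so facial discrimination by the oxazaborolidine may be weak. The fallback sets out from 3 and returns at 4. Luche reduction (NaBH4, CeCl3·7H2O, MeOH, 0 °C) gives racemic 7,9,9-trimethyl-1,4-dioxaspiro[4.5]dec-7-en-6-ol F4. Steglich esterification with (S)-2-methoxy-2-phenylacetic acid and chromatographic separation of the two diastereomeric esters gives (6S)-7,9,9-trimethyl-1,4-dioxaspiro[4.5]dec-7-en-6-yl (2S)-2-methoxy-2-phenylacetate F5. Methanolysis (K2CO3, MeOH, rt) releases 4.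

Step 9. Condensation of the α-branched, vinylogously deactivated polyenal with the bulky sulfonylacetate may be sluggish, and hydride may add at a vinylogous (1,6 or 1,8) position instead of 1,4. The fallback sets out from 6 and 16 and returns at 18; it is a classical C-alkylation of the sulfonylacetate. Aldehyde 16 is reduced (NaBH4, MeOH, 0 °C) to methyl (2E,4E,6E,8E,10E)-12-hydroxy-2,7,11-trimethyldodeca-2,4,6,8,10-pentaenoate F2. This is converted (PBr3, Et2O, −20 °C, dark) into methyl (2E,4E,6E,8E,10E)-12-bromo-2,7,11-trimethyldodeca-2,4,6,8,10-pentaenoate F3, which is used at once to alkylate the potassium enolate of 6 (K2CO3, acetone, 0 °C to rt) to give 18.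

Further compounds
F1 | step 10 | (8S)-7,9,9-trimethyl-8-{[(4-methylphenyl)sulfonyl]methyl}-1,4-dioxaspiro[4.5]dec-6-ene | Cc1ccc(cc1)S(=O)(=O)C[C@@H]1C(C)=CC2(OCCO2)CC1(C)C
F2 | step 9 | methyl (2E,4E,6E,8E,10E)-12-hydroxy-2,7,11-trimethyldodeca-2,4,6,8,10-pentaenoate | COC(=O)/C(C)=C/C=C/C=C(C)/C=C/C=C(C)/CO
F3 | step 9 | methyl (2E,4E,6E,8E,10E)-12-bromo-2,7,11-trimethyldodeca-2,4,6,8,10-pentaenoate | COC(=O)/C(C)=C/C=C/C=C(C)/C=C/C=C(C)/CBr
F4 | step 3 | 7,9,9-trimethyl-1,4-dioxaspiro[4.5]dec-7-en-6-ol (racemic) | OC1C(C)=CC(C)(C)CC12OCCO2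
F5 | step 3 | (6S)-7,9,9-trimethyl-1,4-dioxaspiro[4.5]dec-7-en-6-yl (2S)-2-methoxy-2-phenylacetate | CO[C@H](C(=O)O[C@H]1C(C)=CC(C)(C)CC12OCCO2)c1ccccc1
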